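With the octane chain counted from the benzylic carbon (C1) to the terminal methyl (C8), the target is a syn-3,5-diacetate in which O5 lies 1,3 to O3 and C5 lies 1,3 to C7. This double 1,3-relationship is what the key step exploits: C5–O is disconnected to an allylic alcohol of undefined configuration at C7 flanking a C5=C6 alkene, so only C3 needs a chiral reagent. In one operation Re(VII) carries the hydroxyl from C7 to C5 while benzaldehyde dimethyl acetal clasps O3 and O5 into an all-equatorial 2-phenyl-1,3-dioxane ring, forming three C–O bonds and two stereocentres. The precursor is the (3S,5E)-oct-5-ene-3,7-diol, a C7 epimer mixture, carrying the TBS-protected guaiacyl ring on C1.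

Key step: step 5

Remark: Ar stands for 4-(tert-butyldimethylsilyloxy)-3-methoxyphenyl. Chain locants are those defined above. Ester 1 and borane 5 (pentane solution) are assumed to be catalogue items.

Step 1
Reactants: 1 methyl 3-(4-hydroxy-3-methoxyphenyl)propanoate (methyl dihydroferulate)
Product: 2 methyl 3-[4-(tert-butyldimethylsilyloxy)-3-methoxyphenyl]propanoate
Conditions: TBSCl, imidazole, DMF, rt
Reagents that add atoms: tert-butyldimethylsilyl chloride, CC(C)(C)[Si](C)(C)Cl
Why: Imidazole-promoted O-silylation of a phenol is routine, and the aryl TBS ether should tolerate hydride, allylborane, ruthenium carbene, perrhenic acid and neutral hydrogenation yet leave with fluoride in the presence of acetates.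

Step 2
Reactants: 2 methyl 3-[4-(tert-butyldimethylsilyloxy)-3-methoxyphenyl]propanoate
Product: 4 3-[4-(tert-butyldimethylsilyloxy)-3-methoxyphenyl]propanal, via aluminium hemiacetal 3 (not isolated)
Conditions: DIBAL-H (1.05 equiv), toluene, −78 °C; MeOH quench at −78 °C, aq. Rochelle salt
Reagents that add atoms: none
Why: Partial ester reduction with DIBAL-H relies on the tetrahedral aluminium hemiacetal 3 persisting at −78 °C, so the aldehyde is released only on quenching and is not reduced further.

Step 3
Reactants: 4 3-[4-(tert-butyldimethylsilyloxy)-3-methoxyphenyl]propanal; 5 (+)-B-allyldiisopinocampheylborane (the reagent derived from (−)-α-pinene)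
Product: 7 (3S)-1-[4-(tert-butyldimethylsilyloxy)-3-methoxyphenyl]hex-5-en-3-ol, via homoallyl borinate 6 (not isolated)
Conditions: 5 (1.2 equiv, 1 M in pentane), Et2O, −100 °C; then HOCH2CH2NH2, 0 °C → rt, filtration
Reagents that add atoms: (+)-B-allyldiisopinocampheylborane 5 (delivers the allyl group), C=CCB([C@H]1C[C@H]2C[C@@H]([C@@H]1C)C2(C)C)[C@H]1C[C@H]2C[C@@H]([C@@H]1C)C2(C)C
Why: Brown asymmetric allylboration proceeds through a closed chair (Zimmerman–Traxler) transition state in which the isopinocampheyl groups derived from (−)-α-pinene expose the Re face of an unbranched aliphatic aldehyde, which sets C3 as S, and the non-oxidative ethanolamine work-up spares the base-sensitive aryl silyl ether.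

Step 4
Reactants: 7 (3S)-1-[4-(tert-butyldimethylsilyloxy)-3-methoxyphenyl]hex-5-en-3-ol; 8 racemic but-3-en-2-ol
Product: 9 (3S,5E)-1-[4-(tert-butyldimethylsilyloxy)-3-methoxyphenyl]oct-5-ene-3,7-diol (both C7 epimers)
Conditions: Hoveyda–Grubbs II (5 mol %), 8 (4 equiv), 1,4-benzoquinone (10 mol %), CH2Cl2, 40 °C
Reagents that add atoms: but-3-en-2-ol 8, CC(O)C=C
Why: Olefin cross-metathesis pairs a rapidly reacting terminal homoallylic alkene with an excess of a slowly dimerising secondary allylic alcohol, loss of ethene drives the reaction towards the E heterodimer, C3 is not touched, and C7 is left as an epimer mixture on purpose because step 5 erases it.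

Step 5
Reactants: 9 (3S,5E)-1-[4-(tert-butyldimethylsilyloxy)-3-methoxyphenyl]oct-5-ene-3,7-diol (both C7 epimers); 10 benzaldehyde dimethyl acetal
Product: 12 (2S,4S,6S)-4-{2-[4-(tert-butyldimethylsilyloxy)-3-methoxyphenyl]ethyl}-2-phenyl-6-[(E)-prop-1-enyl]-1,3-dioxane (all-cis), via transposed syn-3,5-diol 11 (not isolated)
Conditions: Re2O7 (5 mol %), PhCH(OMe)2 (2.5 equiv), CH2Cl2, 0 °C → rt; Et3N quench
Reagents that add atoms: benzaldehyde dimethyl acetal 10, COC(OC)c1ccccc1
Why: The C7 hydroxyl condenses with Re2O7 to a perrhenate ester, which passes its oxygen suprafacially through a chair-like [3,3] array (at the limit a tight allyl cation–perrhenate pair) to C5 and back, so that 9, both C5 epimers of the transposed diol and their alkene isomers stay in equilibrium. The closest known reaction type is exactly this one, the Re(VII)-catalysed 1,3-transposition of allylic alcohols that is steered by a neighbouring hydroxyl and drained as a benzylidene acetal. The 1,3-dioxane ring closes by acid-catalysed acetal exchange: one hydroxyl of 11 replaces a methoxy group of 10, loss of the second methanol gives an oxocarbenium ion, and the other hydroxyl adds to its carbon in a 6-endo-trig closure. C5 is controlled thermodynamically by the fixed 3S centre, because only the syn isomer seats the arylethyl and propenyl groups both equatorial on the chair, and the acetal carbon follows the same bias by placing phenyl equatorial; mismatched acetals can reopen by methanol exchange or at their allylic C5–O bond. The step needs regioselection between C5–OH and C7–OH, which the substrate secures through the 1,3-spacing of O3 and O5, since O3 and O7 could be bridged only in an eight-membered ring containing an E alkene. It also needs the transposition to outrun Prins closure of an O3 oxocarbenium ion onto C5=C6 and alkylation of the arene, which the electron-withdrawing C7 oxygen on that alkene, the silylated (less donating) phenol oxygen and the low temperature should ensure, and any Z-propenyl acetal is harmless because step 6 removes the alkene.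

Step 6
Reactants: 12 (2S,4S,6S)-4-{2-[4-(tert-butyldimethylsilyloxy)-3-methoxyphenyl]ethyl}-2-phenyl-6-[(E)-prop-1-enyl]-1,3-dioxane
Product: 14 (3S,5R)-1-[4-(tert-butyldimethylsilyloxy)-3-methoxyphenyl]octane-3,5-diol, via saturated propyl dioxane 13 (not isolated)
Conditions: H2 (1 atm), 20 % Pd(OH)2/C, EtOAc–EtOH, rt
Reagents that add atoms: none
Why: Heterogeneous catalytic hydrogenation should saturate the disubstituted alkene first and then hydrogenolyse the two benzylic C–O bonds of the acetal to toluene, a sequence that breaks no bond at C3 or C5, so both stereocentres are retained, while the aryl silyl ether is inert in a neutral solvent.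

Step 7
Reactants: 14 (3S,5R)-1-[4-(tert-butyldimethylsilyloxy)-3-methoxyphenyl]octane-3,5-diol
Product: 15 (3S,5R)-1-[4-(tert-butyldimethylsilyloxy)-3-methoxyphenyl]octane-3,5-diyl diacetate
Conditions: Ac2O, pyridine, DMAP (cat.), CH2Cl2, 0 °C → rt
Reagents that add atoms: acetic anhydride, CC(=O)OC(C)=O
Why: DMAP-catalysed acylation takes place at oxygen with retention at C3 and C5, and the silyl ether keeps the phenol out of the reaction.

Step 8
Reactants: 15 (3S,5R)-1-[4-(tert-butyldimethylsilyloxy)-3-methoxyphenyl]octane-3,5-diyl diacetate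
Product: 16 (3S,5R)-1-(4-hydroxy-3-methoxyphenyl)octane-3,5-diyl diacetate (CNP0240815.1)
Conditions: TBAF, AcOH (1:1), THF, 0 °C
Reagents that add atoms: none
Why: Fluoride-induced desilylation is fast for aryl silyl ethers because phenoxide is a good leaving group on silicon, and the acetic acid buffer protonates it at once so that neither acetate is hydrolysed or transferred.

Compound list
1 | methyl 3-(4-hydroxy-3-methoxyphenyl)propanoate | COC(=O)CCc1ccc(O)c(OC)c1 | starting material
2 | methyl 3-[4-(tert-butyldimethylsilyloxy)-3-methoxyphenyl]propanoate | COC(=O)CCc1ccc(O[Si](C)(C)C(C)(C)C)c(OC)c1 | intermediate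
3 | diisobutylaluminium hemiacetal of 2 (1-methoxy-3-arylpropoxy-diisobutylalane) | COC(CCc1ccc(O[Si](C)(C)C(C)(C)C)c(OC)c1)O[Al](CC(C)C)CC(C)C | intermediate
4 | 3-[4-(tert-butyldimethylsilyloxy)-3-methoxyphenyl]propanal | O=CCCc1ccc(O[Si](C)(C)C(C)(C)C)c(OC)c1 | intermediate
5 | (+)-B-allyldiisopinocampheylborane, from (−)-α-pinene | C=CCB([C@H]1C[C@H]2C[C@@H]([C@@H]1C)C2(C)C)[C@H]1C[C@H]2C[C@@H]([C@@H]1C)C2(C)C | starting material
6 | (3S)-1-arylhex-5-en-3-yl diisopinocampheylborinate | C=CC[C@H](CCc1ccc(O[Si](C)(C)C(C)(C)C)c(OC)c1)OB([C@H]1C[C@H]2C[C@@H]([C@@H]1C)C2(C)C)[C@H]1C[C@H]2C[C@@H]([C@@H]1C)C2(C)C | intermediate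
7 | (3S)-1-[4-(tert-butyldimethylsilyloxy)-3-methoxyphenyl]hex-5-en-3-ol | C=CC[C@H](CCc1ccc(O[Si](C)(C)C(C)(C)C)c(OC)c1)O | intermediate
8 | racemic but-3-en-2-ol | CC(O)C=C | starting material
9 | (3S,5E)-1-[4-(tert-butyldimethylsilyloxy)-3-methoxyphenyl]oct-5-ene-3,7-diol, both C7 epimers | CC(O)/C=C/C[C@H](CCc1ccc(O[Si](C)(C)C(C)(C)C)c(OC)c1)O | intermediate
10 | benzaldehyde dimethyl acetal | COC(OC)c1ccccc1 | starting material
11 | (3S,5S,6E)-1-[4-(tert-butyldimethylsilyloxy)-3-methoxyphenyl]oct-6-ene-3,5-diol (syn) | C/C=C/[C@@H](O)C[C@H](CCc1ccc(O[Si](C)(C)C(C)(C)C)c(OC)c1)O | intermediate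
12 | (2S,4S,6S)-4-(2-arylethyl)-2-phenyl-6-[(E)-prop-1-enyl]-1,3-dioxane, all-cis | C/C=C/[C@@H]1C[C@H](CCc2ccc(O[Si](C)(C)C(C)(C)C)c(OC)c2)O[C@H](c2ccccc2)O1 | intermediate
13 | (2R,4S,6R)-4-(2-arylethyl)-2-phenyl-6-propyl-1,3-dioxane, all-cis | CCC[C@@H]1C[C@H](CCc2ccc(O[Si](C)(C)C(C)(C)C)c(OC)c2)O[C@H](c2ccccc2)O1 | intermediate
14 | (3S,5R)-1-[4-(tert-butyldimethylsilyloxy)-3-methoxyphenyl]octane-3,5-diol | CCC[C@H](C[C@H](CCc1ccc(O[Si](C)(C)C(C)(C)C)c(OC)c1)O)O | intermediate
15 | (3S,5R)-1-[4-(tert-butyldimethylsilyloxy)-3-methoxyphenyl]octane-3,5-diyl diacetate | CCC[C@H](C[C@H](CCc1ccc(O[Si](C)(C)C(C)(C)C)c(OC)c1)OC(C)=O)OC(C)=O | intermediate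
16 | (3S,5R)-1-(4-hydroxy-3-methoxyphenyl)octane-3,5-diyl diacetate | CCC[C@H](C[C@H](CCc1ccc(O)c(OC)c1)OC(C)=O)OC(C)=O | target

Total step count: 8. Longest linear sequence: 8 steps, from 1 to 16.

Steps most likely to fail

1. Step 5. The equilibration may stall before all material has drained into the syn acetal, for instance through slow interconversion of the C5 epimers that arise from one of the C7 epimers. Cationic side paths may also consume the diol: Prins closure, oxonia-Cope scrambling of C3, alkylation of the arene or dehydration. In the fallback, C5 is set by a second reagent-controlled allylboration instead of by relay from C3. It sets out from 7. TESCl and imidazole give the triethylsilyl ether F1. Johnson–Lemieux cleavage of the terminal alkene (cat. OsO4, NaIO4, 2,6-lutidine, dioxane–water) gives the β-silyloxy aldehyde F2. Borane 5 then adds its allyl group, the future C6–C8, again to the Re face, which here is the 5R sense. This gives the borinate F3 and, after ethanolamine, the syn homoallylic alcohol F4. PPTS in methanol removes the triethylsilyl group to give the ene-diol F5. Hydrogenation of its terminal alkene (H2, Pd/C, EtOAc) comes back to the route at 14.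

2. Step 4. Self-metathesis of 7, slow turnover with the hindered allylic alcohol partner, or ruthenium hydride-mediated isomerisation of allylic alcohols to ketones may erode the conversion to the heterodimer. In the fallback, the C5=C6 bond is made by carbonyl olefination instead of metathesis. It sets out from 7. Johnson–Lemieux cleavage of the unprotected alcohol gives the β-hydroxy aldehyde F6, which is used crude. A Wittig reaction with 1-(triphenylphosphoranylidene)propan-2-one in CH2Cl2 gives the E-enone F7. Luche reduction (NaBH4, CeCl3·7H2O, MeOH, −40 °C) comes back to the route at 9 as the same C7 epimer mixture.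

3. Step 6. Palladium may hydrogenolyse the allylic C5–O bond before the alkene is saturated, which would remove the oxygen just installed, or the acetal cleavage may stall. In the fallback, both operations are done without a metal surface. It sets out from 12. Diimide reduction (2-nitrobenzenesulfonyl hydrazide, Et3N, CH2Cl2, rt) should give 13, now isolated. Acid-catalysed transacetalisation (cat. CSA, MeOH, rt), to which the aryl silyl ether is stable, comes back to the route at 14. New compounds: none F0.

Further compounds
F1 | step 5 | triethylsilyl ether of 7, (3S)-1-aryl-3-(triethylsilyloxy)hex-5-ene | C=CC[C@H](CCc1ccc(O[Si](C)(C)C(C)(C)C)c(OC)c1)O[Si](CC)(CC)CC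
F2 | step 5 | (3S)-5-aryl-3-(triethylsilyloxy)pentanal | O=CC[C@H](CCc1ccc(O[Si](C)(C)C(C)(C)C)c(OC)c1)O[Si](CC)(CC)CC
F3 | step 5 | (4R,6S)-8-aryl-6-(triethylsilyloxy)oct-1-en-4-yl diisopinocampheylborinate | C=CC[C@H](C[C@H](CCc1ccc(O[Si](C)(C)C(C)(C)C)c(OC)c1)O[Si](CC)(CC)CC)OB([C@H]1C[C@H]2C[C@@H]([C@@H]1C)C2(C)C)[C@H]1C[C@H]2C[C@@H]([C@@H]1C)C2(C)C
F4 | step 5 | (4R,6S)-8-aryl-6-(triethylsilyloxy)oct-1-en-4-ol | C=CC[C@H](C[C@H](CCc1ccc(O[Si](C)(C)C(C)(C)C)c(OC)c1)O[Si](CC)(CC)CC)O
F5 | step 5 | (3S,5R)-1-aryloct-7-ene-3,5-diol | C=CC[C@H](C[C@H](CCc1ccc(O[Si](C)(C)C(C)(C)C)c(OC)c1)O)O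
F6 | step 4 | (3S)-5-aryl-3-hydroxypentanal | O=CC[C@H](CCc1ccc(O[Si](C)(C)C(C)(C)C)c(OC)c1)O
F7 | step 4 | (3E,6S)-8-aryl-6-hydroxyoct-3-en-2-one | CC(=O)/C=C/C[C@H](CCc1ccc(O[Si](C)(C)C(C)(C)C)c(OC)c1)O
F0 | step 6 | none | none
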